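At 8.00 min the summer run, with twice the activator of the noon run, held 22.2% of ring against 11.5%. So I took the ring rate as proportional to activator, and I had to decide how to charge the next flask: all at once, with starting material fed, or with activator fed.

| flask | starting material | activator | protic impurity | remark | time |
|---|---|---|---|---|---|
| summer | 0.10 M | 0.12 M | 2 mM | run made earlier |  |
| noon | 0.10 M | 0.060 M | 2 mM | run made earlier |  |
| cedar | 0.10 M | 0.120 M | 2.00 mM | everything together at the start | 50 min |
| birch | 0.10 M (fed, over 40 min) | 0.120 M | 2.00 mM | all else is in the flask from the start; the feed brings no volume worth counting | 50 min |
| maple | 0.10 M | 0.120 M (fed, over 40 min) | 2.00 mM | all else is in the flask from the start; the feed brings no volume worth counting | 50 min |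

| run | time / min | ring / % |
|---|---|---|
| summer | 4.00 | 11.1 |
| summer | 8.00 | 22.2 |
| summer | 15.0 | 35.3 |
| summer | 25.0 | 42.1 |
| summer | 50.0 | 48.8 |
| noon | 1.33 | 0.5 |
| noon | 2.50 | 2.6 |
| noon | 4.00 | 5.0 |
| noon | 8.00 | 11.5 |
| noon | 15.0 | 19.6 |

(standard deviation of a reading: 0.5 percentage points)

1. the flask with the highest amount of ring, in percent of the starting material charged ("all alike" if they lie within 1.5 percentage points) (cedar / birch / maple / all alike)
2. final ring, as a percentage of the starting material charged, in cedar
3. final ring, as a percentage of the starting material charged, in birch
4. final ring, as a percentage of the starting material charged, in maple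

- a reading or a percentage of ring counts all its forms, free or not

I worked with the fraction left. The summer ring slope fell to a quarter between the early and late intervals, yet the fraction not yet ring fell from 8.00 min to 25.0 min to just 0.744 of its value. Two readings stood open: the activator was failing, which these runs could not exclude, or a rival was taking starting material. I assumed a rival needing no activator and second order in starting material; both runs share one charge of starting material, so this stayed an assumption.

Write [A] and [B] for starting material and activator. Summer's final 48.8%, with the whole rest counted as lost, means 0.953 of ring per unit lost. Reading that at [A] of half the charge and [B] at its charge gave g = 0.397, the selectivity factor, so that ring per unit lost is g[B]/[A].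

Cedar repeats summer. For birch, the early fraction left gave a ring rate constant of 0.0314 min⁻¹. Balancing the feed against ring and rival, with activator held at its charge, gave a steady [A] of 0.0422 M, so a ring share of what reacts of 53.0%. For maple, half of each charge gave a share of 32.3%. My birch share stood above both my maple share and summer's final ring, so I chose to feed starting material.

The forecast differed: cedar first, at 49%, then maple at 43% and birch at 34%, with the remark “Maple loses contact time but protects activator”.

Birch ended at 54.3%, cedar at 48.8% and maple at 22.5%.

    starting material + activator → activated form (k = 0.0120 M⁻¹ s⁻¹)
    activated form → ring (k = 0.00530 s⁻¹)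
    starting material + activated form → open dimer (k = 0.00380 M⁻¹ s⁻¹)
    starting material + protic impurity → quenched substrate (k = 0.530 M⁻¹ s⁻¹)
    2 starting material → homo dimer (k = 0.0130 M⁻¹ s⁻¹)
    crystals ⇌ ring, rate k6*(cs6 - [ring]) while solid is left; crystals form when [ring] > cs6 (solubility = 31.0 mM, k = 0.0510 s⁻¹)

At 50.0 min homo dimer, each counted as two, stood at 28.1% in birch, 45.1% in cedar and 72.1% in maple. At 25.0 min birch held starting material at 22.0% of the whole charge and activator at 76.5% of its own charge, which puts g[B]/[A] at 1.66. From then until 40.0 min birch gained 1.58 of ring per unit of homo dimer.

(The earlier runs and the new flask are calculated from invented constants, and the scatter is random.)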